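**Retrosynthetic overview**
1. Cut the ring alkene between C5 and C4 (benzoxepine numbering: O1, C2, C3, C4, C5). C5 goes back to an aryl formyl carbon and C4 to an allylic CH2Cl carbon, so both are natural acceptor carbons in one open-chain precursor.
2. The formyl carbon is polarity-reversed as its N-tosylhydrazone, which gives an aryldiazomethane with a donor carbon. Palladium joins it to the allyl unit by carbene migratory insertion and β-hydride elimination. This makes C4=C5, keeps C3=CH2 and closes the ring in one operation.
3. The precursor comes from stearoyl chloride (ester C–O) and 3-chloro-2-(chloromethyl)prop-1-ene (aryl ether C–O) on 5-(hydroxymethyl)salicylaldehyde.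
4. Ring order: the benzene ring is bought. The seven-membered oxepine ring is the only ring made, and it is made in the last step.

Assumption: the SMILES has no stereocentre and C4=C5 is locked cis by the seven-membered ring, so the target is achiral and needs no enantiocontrol. The acyl chain is read as octadecanoyl (17 carbons after the carbonyl).

**Step 1**
Reactants: 1 2-hydroxy-5-(hydroxymethyl)benzaldehyde; 2 3-chloro-2-(chloromethyl)prop-1-ene
Product: 3 2-{[2-(chloromethyl)prop-2-en-1-yl]oxy}-5-(hydroxymethyl)benzaldehyde
Conditions: 2 (5 equiv), K2CO3 (1.5 equiv), MeCN, 60 °C, 6 h; excess 2 distilled off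
Reagents that add atoms: 3-chloro-2-(chloromethyl)prop-1-ene (2), C=C(CCl)CCl
Why: Williamson ether synthesis, in which K2CO3 deprotonates only the acidic salicylaldehyde phenol and not the benzylic alcohol, SN2 and SN2' attack on 2 give the same product, the large excess of 2 holds the reaction at mono-substitution, and no stereocentre is formed.

**Step 2**
Reactants: 3 2-{[2-(chloromethyl)prop-2-en-1-yl]oxy}-5-(hydroxymethyl)benzaldehyde; 4 octadecanoyl chloride (stearoyl chloride)
Product: 5 (4-{[2-(chloromethyl)prop-2-en-1-yl]oxy}-3-formylphenyl)methyl octadecanoate
Conditions: 4 (1.1 equiv), pyridine (1.5 equiv), CH2Cl2, 0 °C to rt, 2 h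
Reagents that add atoms: octadecanoyl chloride (4), ClC(=O)CCCCCCCCCCCCCCCCC
Why: O-acylation (nucleophilic acyl substitution) of the only free hydroxyl group, under conditions to which the aldehyde, aryl ether and allylic chloride are inert, with no stereocentre formed.

**Step 3 (key step)**
Reactants: 5 (4-{[2-(chloromethyl)prop-2-en-1-yl]oxy}-3-formylphenyl)methyl octadecanoate; 6 4-methylbenzenesulfonohydrazide (TsNHNH2)
Product: 9 (3-methylidene-2,3-dihydro-1-benzoxepin-7-yl)methyl octadecanoate, via N-tosylhydrazone 7 (not isolated), via aryldiazomethane 8 (not isolated)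
Conditions: (a) 6 (1.05 equiv), 4 Å MS, 1,4-dioxane, 50 °C, 1 h; (b) this solution added by syringe pump over 8 h to Pd2(dba)3 (5 mol %), P(2-furyl)3 (20 mol %), K2CO3 (3 equiv), 1,4-dioxane, 90 °C, final 0.01 M
Reagents that add atoms: none
Why: Proposed new method: condensation gives 7, and because 7 is fed slowly into an excess of catalyst, zerovalent palladium first ionises the allylic chloride to an η3-allyl divalent palladium chloride (which also masks the alkene against intramolecular dipolar cycloaddition), K2CO3 then causes Bamford–Stevens loss of sulfinate to unveil 8, whose now nucleophilic former formyl carbon attacks the tethered electrophilic palladium centre with loss of N2, the allyl ligand (two equivalent termini) migrates onto the carbene carbon to form C4–C5 and the seven-membered ring, and syn β-hydride elimination from C4, the only β-position, gives the necessarily cis C4=C5 alkene beside the intact exocyclic methylene with no stereocentre formed; the closest known reaction type is the intermolecular palladium-catalysed carbene cross-coupling of N-sulfonylhydrazones with allyl or benzyl halides to give 1,3-dienes and styrenes (Barluenga-type coupling).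

**Compound list**
1 | 2-hydroxy-5-(hydroxymethyl)benzaldehyde | O=Cc1cc(CO)ccc1O | starting material
2 | 3-chloro-2-(chloromethyl)prop-1-ene | C=C(CCl)CCl | starting material
3 | 2-{[2-(chloromethyl)prop-2-en-1-yl]oxy}-5-(hydroxymethyl)benzaldehyde | O=Cc1cc(CO)ccc1OCC(=C)CCl | intermediate
4 | octadecanoyl chloride | ClC(=O)CCCCCCCCCCCCCCCCC | starting material
5 | (4-{[2-(chloromethyl)prop-2-en-1-yl]oxy}-3-formylphenyl)methyl octadecanoate | O=Cc1cc(COC(=O)CCCCCCCCCCCCCCCCC)ccc1OCC(=C)CCl | intermediate
6 | 4-methylbenzenesulfonohydrazide | Cc1ccc(cc1)S(=O)(=O)NN | starting material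
7 | (E)-N-tosylhydrazone of 5 | Cc1ccc(cc1)S(=O)(=O)N/N=C/c1cc(COC(=O)CCCCCCCCCCCCCCCCC)ccc1OCC(=C)CCl | intermediate
8 | (4-{[2-(chloromethyl)prop-2-en-1-yl]oxy}-3-(diazomethyl)phenyl)methyl octadecanoate | [N-]=[N+]=Cc1cc(COC(=O)CCCCCCCCCCCCCCCCC)ccc1OCC(=C)CCl | intermediate
9 | (3-methylidene-2,3-dihydro-1-benzoxepin-7-yl)methyl octadecanoate (CNP0302126.0, achiral) | C=C1C=Cc2cc(COC(=O)CCCCCCCCCCCCCCCCC)ccc2OC1 | target

**Total step count:** 3. **Longest linear sequence:** 3.

**Steps most likely to fail, with fallbacks**

Step 3 is the most likely to fail.
- Free 8 may undergo intramolecular dipolar cycloaddition onto the tethered alkene.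
- The sulfinate may trap the allylpalladium species as an allyl sulfone.
- The eight-membered palladacycle needed for insertion may lose out to oligomerisation.

The fallback sets out from 5 and comes back at 9. It reverses the polarity of the other partner instead. Indium powder and NaI in DMF (0.01 M, rt to 50 °C) turn the allylic chloride of 5 into an allylindium donor. This adds to the untouched formyl group and gives racemic (5-hydroxy-3-methylidene-2,3,4,5-tetrahydro-1-benzoxepin-7-yl)methyl octadecanoate F1. MsCl and Et3N in CH2Cl2 at 0 °C convert F1 into the labile benzylic mesylate (5-[(methanesulfonyl)oxy]-3-methylidene-2,3,4,5-tetrahydro-1-benzoxepin-7-yl)methyl octadecanoate F2. DBU in the same flask eliminates F2 across C4–C5 to give 9. The transient stereocentre at C5 is destroyed in this elimination. The cost is one extra step.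

Step 1 is second. Double substitution of 2 by two phenoxides would give the bis(aryl) ether and lower the yield of 3. The fallback sets out from 1 and comes back at 3. It uses a monofunctional electrophile and installs the chlorine afterwards. Compound 1 is O-alkylated with 3-chloro-2-methylprop-1-ene (K2CO3, MeCN, 60 °C) to give 5-(hydroxymethyl)-2-[(2-methylprop-2-en-1-yl)oxy]benzaldehyde F3. Ene-type allylic chlorination of F3 (NCS, PhSeCl 5 mol %, CH2Cl2, rt) then moves the alkene onto the former methyl carbon and gives 3.

Step 2 is the least risky. The electron-rich p-alkoxybenzylic alcohol could be partly converted to the benzylic chloride by the chloride salt that forms. The fallback sets out from 3 and comes back at 5. It activates the alcohol rather than the acid. A Mitsunobu esterification with stearic acid, PPh3 and DIAD in THF at 0 °C forms the alkyl C–O bond by carboxylate attack on the oxyphosphonium ion, with no acid chloride or chloride source present. No new isolable compound arises.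

**Further compounds**
F1 | step 3 | racemic (5-hydroxy-3-methylidene-2,3,4,5-tetrahydro-1-benzoxepin-7-yl)methyl octadecanoate | C=C1CC(O)c2cc(COC(=O)CCCCCCCCCCCCCCCCC)ccc2OC1
F2 | step 3 | racemic (5-[(methanesulfonyl)oxy]-3-methylidene-2,3,4,5-tetrahydro-1-benzoxepin-7-yl)methyl octadecanoate | C=C1CC(OS(C)(=O)=O)c2cc(COC(=O)CCCCCCCCCCCCCCCCC)ccc2OC1
F3 | step 1 | 5-(hydroxymethyl)-2-[(2-methylprop-2-en-1-yl)oxy]benzaldehyde | CC(=C)COc1ccc(CO)cc1C=O
F0 | step 2 | none | none
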